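**Plan**

1. Numbering follows the prostanoid chain: C1 is the ester carbon, C4 the side-chain acetoxy carbon, C5=C6 the E alkene, C8–C12 the ring (C9 ketone, C10=C11, C12 acetoxy) and C14=C15 the Z alkene.
2. The retrosynthesis cuts C5=C6 (Wittig between a C6 lactol and a C1–C5 ketophosphorane), then the C12–O bond (iodolactone), then C7–C8 (Johnson–Claisen), and finally opens the carbocycle to a furylcarbinol (Piancatelli) built from furfural, propargyl bromide and 1-iodopentane.
3. Forward, the cyclopentenone ring arises first, the C6–C7 acetic acid arm is attached at C8, the γ-lactone ring O–C6–C7–C8–C12 closes in the key step, and the lactone is then opened to join C1–C5.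
4. The enabling feature: on the five-membered carbocycle the C12 oxygen is cis to the C7 methylene on the neighbouring C8, and a five-membered lactone bridging C12–O and C8 through C6 and C7 can only be cis-fused, so C8 dictates C12.
5. Stereochemistry: a lipase resolution fixes the C9 carbinol (S), a cis-selective Luche reduction relays it to C11, the suprafacial Claisen shift to C8 and the iodolactonisation to C12. C9 is oxidised at the end, C4 comes from a CBS reduction, the Z alkene from alkyne semihydrogenation and the E alkene from the stabilised ylide.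

Key step: step 9

Assumption: the lipase acetylates the (R)-alcohol of 4-hydroxycyclopent-2-enones faster, as is usual for this class, so the (S)-alcohol is the one recovered unreacted.

**Route**

Step 1
Reactants: 1 furfural; 2 propargyl bromide
Product: 4 rac-1-(furan-2-yl)but-3-yn-1-ol, via allenylzinc bromide 3 (not isolated)
Conditions: Zn dust, THF, 0 °C → rt (Barbier mode); H2O work-up
Reagents that add atoms: none
Why: Barbier propargylation, in which the allenylzinc species adds to the aldehyde through a cyclic SE2′ transition state and should give the homopropargylic alcohol; the carbinol centre is racemic and is erased in step 3.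

Step 2
Reactants: 4 rac-1-(furan-2-yl)but-3-yn-1-ol; 5 1-iodopentane
Product: 7 rac-1-(furan-2-yl)non-3-yn-1-ol, via dilithio alkoxide-acetylide 6 (not isolated)
Conditions: n-BuLi (2.1 equiv), THF, −78 → −20 °C; then 5, DMPU, −20 °C → rt; H2O work-up
Reagents that add atoms: none
Why: Acetylide alkylation of an alkoxide/acetylide dianion; the alkyne C–H is far more acidic than any furan C–H, and the acetylide carbon should outcompete the lithium alkoxide for the primary iodide.

Step 3
Reactants: 7 rac-1-(furan-2-yl)non-3-yn-1-ol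
Product: 9 rac-4-hydroxy-2-(oct-2-yn-1-yl)cyclopent-2-en-1-one, via rac-trans-4-hydroxy-5-(oct-2-yn-1-yl)cyclopent-2-en-1-one 8 (not isolated)
Conditions: ZnCl2, dioxane/H2O, reflux; then Na2HPO4 to pH 8, 60 °C, same flask
Reagents that add atoms: water, O
Why: Piancatelli rearrangement (furfuryl cation, water addition, ring opening, conrotatory 4π closure to the trans-4-hydroxy-5-alkyl enone) followed by the usual mild-base isomerisation to the thermodynamically preferred 2-alkyl enone; the product is racemic.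

Step 4
Reactants: 9 rac-4-hydroxy-2-(oct-2-yn-1-yl)cyclopent-2-en-1-one
Product: 10 (4S)-4-hydroxy-2-(oct-2-yn-1-yl)cyclopent-2-en-1-one
Conditions: Burkholderia cepacia lipase (Amano PS), vinyl acetate, MTBE, 30 °C, run past half conversion; chromatography
Reagents that add atoms: none
Why: Lipase-catalysed kinetic resolution by irreversible transesterification; the enzyme should acetylate the (R)-alcohol and leave the (S)-alcohol, whose optical purity rises as conversion passes one half.

Step 5
Reactants: 10 (4S)-4-hydroxy-2-(oct-2-yn-1-yl)cyclopent-2-en-1-one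
Product: 11 (4S)-4-[(tert-butyldimethylsilyl)oxy]-2-(oct-2-yn-1-yl)cyclopent-2-en-1-one
Conditions: TBSCl, imidazole, DMF, 0 °C → rt
Reagents that add atoms: tert-butyldimethylsilyl chloride, CC(C)(C)[Si](C)(C)Cl
Why: Standard silylation of a secondary alcohol under conditions too mild to eliminate the β-oxygen; the stereocentre is not touched.

Step 6
Reactants: 11 (4S)-4-[(tert-butyldimethylsilyl)oxy]-2-(oct-2-yn-1-yl)cyclopent-2-en-1-one
Product: 12 (1R,4S)-4-[(tert-butyldimethylsilyl)oxy]-2-(oct-2-yn-1-yl)cyclopent-2-en-1-ol (cis)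
Conditions: NaBH4, CeCl3·7H2O, MeOH, −78 °C
Reagents that add atoms: none
Why: Luche 1,2-reduction; hydride should attack the ring face opposite the silyloxy group, so the new carbinol (C11, R) is cis to the C9 oxygen.

Step 7
Reactants: 12 (1R,4S)-4-[(tert-butyldimethylsilyl)oxy]-2-(oct-2-yn-1-yl)cyclopent-2-en-1-ol; 13 triethyl orthoacetate
Product: 15 ethyl 2-[(1R,5S)-5-[(tert-butyldimethylsilyl)oxy]-2-(oct-2-yn-1-yl)cyclopent-2-en-1-yl]acetate, via ethyl ketene acetal 14 (not isolated)
Conditions: MeC(OEt)3 (excess), EtCO2H (cat.), 140 °C, EtOH distilled off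
Reagents that add atoms: none
Why: Johnson–Claisen rearrangement; the [3,3] shift is suprafacial, so the C7–C8 bond forms on the face that carried the C11–O bond, which sets C8 (R, cis to the silyloxy group) and moves the alkene to C11=C12.

Step 8
Reactants: 15 ethyl 2-[(1R,5S)-5-[(tert-butyldimethylsilyl)oxy]-2-(oct-2-yn-1-yl)cyclopent-2-en-1-yl]acetate
Product: 16 2-[(1R,5S)-5-[(tert-butyldimethylsilyl)oxy]-2-(oct-2-yn-1-yl)cyclopent-2-en-1-yl]acetic acid
Conditions: LiOH, THF/MeOH/H2O, rt; then 0.5 M HCl to pH 4, 0 °C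
Reagents that add atoms: lithium hydroxide, [Li+].[OH-]
Why: Ester saponification; the silyl ether is stable to aqueous hydroxide at room temperature, and C8 is β to the carbonyl and cannot epimerise.

Step 9
Reactants: 16 2-[(1R,5S)-5-[(tert-butyldimethylsilyl)oxy]-2-(oct-2-yn-1-yl)cyclopent-2-en-1-yl]acetic acid
Product: 17 (3aS,4S,6S,6aS)-4-[(tert-butyldimethylsilyl)oxy]-6-iodo-6a-(oct-2-yn-1-yl)hexahydro-2H-cyclopenta[b]furan-2-one (cis-fused, iodine trans to the lactone oxygen)
Conditions: I2, NaHCO3, THF/H2O, 0 °C, dark; aq. Na2S2O3 quench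
Reagents that add atoms: iodine, II
Why: Iodine forms an iodonium ion on the electron-rich trisubstituted C11=C12 alkene from the face opposite the acetic acid arm, and the carboxylate oxygen opens it anti at the more substituted C12, giving the C12–O bond and a trans C11–I bond. The closest known reaction type is the iodolactonisation of cycloalk-2-enylacetic acids to cis-fused γ-lactones under bicarbonate (kinetic) conditions. The one ring that closes, the γ-lactone O–C6–C7–C8–C12, forms in a 5-exo-trig mode. C12 is controlled by C8, because the two-atom C6–C7 tether can reach C12 only on the face on which it sits, which makes the ring fusion cis; C11 is controlled by the anti addition, which places iodine trans to the new C–O bond. The step needs oxygen at C12 and not C11, secured by Markovnikov opening together with the preference for the five-membered over the bridged six-membered lactone, and it needs the alkene to react before the C14≡C15 alkyne, secured by the much lower nucleophilicity of an alkyne towards iodine and the absence of any internal nucleophile within its reach.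

Step 10
Reactants: 17 (3aS,4S,6S,6aS)-4-[(tert-butyldimethylsilyl)oxy]-6-iodo-6a-(oct-2-yn-1-yl)hexahydro-2H-cyclopenta[b]furan-2-one
Product: 18 (3aS,4S,6aR)-4-[(tert-butyldimethylsilyl)oxy]-6a-(oct-2-yn-1-yl)-3,3a,4,6a-tetrahydro-2H-cyclopenta[b]furan-2-one
Conditions: DBU, toluene, 90 °C
Reagents that add atoms: none
Why: E2 dehydroiodination; C12 bears no hydrogen and C10 has a hydrogen antiperiplanar to iodine, so the alkene can only form at C10=C11, and the neopentyl-type iodide cannot be substituted.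

Step 11
Reactants: 18 (3aS,4S,6aR)-4-[(tert-butyldimethylsilyl)oxy]-6a-(oct-2-yn-1-yl)-3,3a,4,6a-tetrahydro-2H-cyclopenta[b]furan-2-one
Product: 19 (3aS,4S,6aR)-4-[(tert-butyldimethylsilyl)oxy]-6a-[(2Z)-oct-2-en-1-yl]-3,3a,4,6a-tetrahydro-2H-cyclopenta[b]furan-2-one
Conditions: H2 (1 atm), Pd/CaCO3 poisoned with Pb(OAc)2, quinoline, EtOAc, rt, stopped after one equivalent of H2
Reagents that add atoms: none
Why: Lindlar-type semihydrogenation; syn delivery of hydrogen on the poisoned palladium surface gives the Z alkene, and the hindered ring alkene next to the quaternary C12 should be left alone.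

Step 12
Reactants: 19 (3aS,4S,6aR)-4-[(tert-butyldimethylsilyl)oxy]-6a-[(2Z)-oct-2-en-1-yl]-3,3a,4,6a-tetrahydro-2H-cyclopenta[b]furan-2-one
Product: 20 (3aS,4S,6aR)-4-[(tert-butyldimethylsilyl)oxy]-6a-[(2Z)-oct-2-en-1-yl]-3,3a,4,6a-tetrahydro-2H-cyclopenta[b]furan-2-ol (lactol, both anomers)
Conditions: i-Bu2AlH, CH2Cl2, −78 °C; aq. potassium sodium tartrate work-up
Reagents that add atoms: none
Why: Partial reduction of a γ-lactone; the aluminium hemiacetal is stable at −78 °C and releases the lactol only on work-up, so over-reduction should be avoided.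

Step 13
Reactants: 21 methyltriphenylphosphonium bromide; 22 methyl 4-chloro-4-oxobutanoate
Product: 24 methyl 4-oxo-5-(triphenylphosphoranylidene)pentanoate, via methylenetriphenylphosphorane 23 (not isolated)
Conditions: 21 (2 equiv), n-BuLi (2 equiv), THF, 0 °C; then 22 (1 equiv), −78 °C → rt
Reagents that add atoms: none
Why: C-acylation of a phosphorus ylide with transylidation; one equivalent of ylide is acylated by the acid chloride (far more electrophilic than the methyl ester) and the second deprotonates the acylphosphonium salt to the stabilised ketophosphorane.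

Step 14
Reactants: 20 lactol; 24 methyl 4-oxo-5-(triphenylphosphoranylidene)pentanoate
Product: 25 methyl (5E)-7-[(1S,2R,5S)-5-[(tert-butyldimethylsilyl)oxy]-2-hydroxy-2-[(2Z)-oct-2-en-1-yl]cyclopent-3-en-1-yl]-4-oxohept-5-enoate
Conditions: 24 (1.5 equiv), toluene, 70 °C, no added base
Reagents that add atoms: none
Why: Wittig olefination of the open hydroxy-aldehyde form of the lactol with a ketone-stabilised ylide, which should be E-selective; neutral conditions are chosen so the freed tertiary C12 hydroxyl does not add back to the enone.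

Step 15
Reactants: 25 methyl (5E)-7-[(1S,2R,5S)-5-[(tert-butyldimethylsilyl)oxy]-2-hydroxy-2-[(2Z)-oct-2-en-1-yl]cyclopent-3-en-1-yl]-4-oxohept-5-enoate
Product: 26 methyl (4S,5E)-7-[(1S,2R,5S)-5-[(tert-butyldimethylsilyl)oxy]-2-hydroxy-2-[(2Z)-oct-2-en-1-yl]cyclopent-3-en-1-yl]-4-hydroxyhept-5-enoate
Conditions: (R)-2-methyl-CBS-oxazaborolidine (0.2 equiv), catecholborane, toluene, −78 °C; MeOH quench, pH 7 work-up, used at once
Reagents that add atoms: none
Why: Corey–Bakshi–Shibata reduction; the ketone should coordinate the catalyst anti to its larger alkenyl arm, so the (R)-catalyst delivers hydride to the face that gives the 4S allylic alcohol, while catecholborane at −78 °C leaves the alkenes and the ester alone.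

Step 16
Reactants: 26 methyl (4S,5E)-7-[(1S,2R,5S)-5-[(tert-butyldimethylsilyl)oxy]-2-hydroxy-2-[(2Z)-oct-2-en-1-yl]cyclopent-3-en-1-yl]-4-hydroxyhept-5-enoate
Product: 27 methyl (4S,5E)-4-acetoxy-7-[(1S,2R,5S)-2-acetoxy-5-[(tert-butyldimethylsilyl)oxy]-2-[(2Z)-oct-2-en-1-yl]cyclopent-3-en-1-yl]hept-5-enoate
Conditions: Ac2O, Et3N, DMAP (1 equiv), CH2Cl2, 0 °C → 35 °C
Reagents that add atoms: acetic anhydride, CC(=O)OC(C)=O
Why: DMAP-mediated acylation; the secondary C4 hydroxyl should be capped first (forestalling γ-lactonisation onto the ester) and the tertiary C12 hydroxyl follows through the N-acetylpyridinium ion, with only O–H bonds broken so no stereocentre changes.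

Step 17
Reactants: 27 methyl (4S,5E)-4-acetoxy-7-[(1S,2R,5S)-2-acetoxy-5-[(tert-butyldimethylsilyl)oxy]-2-[(2Z)-oct-2-en-1-yl]cyclopent-3-en-1-yl]hept-5-enoate
Product: 28 methyl (4S,5E)-4-acetoxy-7-[(1S,2R,5S)-2-acetoxy-5-hydroxy-2-[(2Z)-oct-2-en-1-yl]cyclopent-3-en-1-yl]hept-5-enoate
Conditions: HF·pyridine, pyridine, THF, 0 °C → rt
Reagents that add atoms: none
Why: Fluoride cleavage of the silyl ether under buffered, non-basic conditions, under which the acetates and the methyl ester should neither cleave nor migrate.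

Step 18
Reactants: 28 methyl (4S,5E)-4-acetoxy-7-[(1S,2R,5S)-2-acetoxy-5-hydroxy-2-[(2Z)-oct-2-en-1-yl]cyclopent-3-en-1-yl]hept-5-enoate
Product: 29 methyl (4S,5E)-4-acetoxy-7-[(1R,2R)-2-acetoxy-2-[(2Z)-oct-2-en-1-yl]-5-oxocyclopent-3-en-1-yl]hept-5-enoate (target)
Conditions: Dess–Martin periodinane, NaHCO3, CH2Cl2, 0 °C
Reagents that add atoms: none
Why: Dess–Martin oxidation of the allylic C9 alcohol to the enone under near-neutral conditions, which should leave the β-acetoxy group in place and C8 unepimerised (its two carbon chains are already trans).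

**Compound list**

1 | furfural | O=Cc1ccco1 | starting material
2 | propargyl bromide | C#CCBr | starting material
3 | allenylzinc bromide | C=C=C[Zn]Br | intermediate (not isolated)
4 | rac-1-(furan-2-yl)but-3-yn-1-ol | OC(CC#C)c1ccco1 | intermediate
5 | 1-iodopentane | CCCCCI | starting material
6 | dilithio alkoxide-acetylide of 4 | [Li]OC(CC#C[Li])c1ccco1 | intermediate (not isolated)
7 | rac-1-(furan-2-yl)non-3-yn-1-ol | CCCCCC#CCC(O)c1ccco1 | intermediate
8 | rac-trans-4-hydroxy-5-(oct-2-yn-1-yl)cyclopent-2-en-1-one (one enantiomer drawn) | CCCCCC#CC[C@H]1[C@H](O)C=CC1=O | intermediate (not isolated)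
9 | rac-4-hydroxy-2-(oct-2-yn-1-yl)cyclopent-2-en-1-one | CCCCCC#CCC1=CC(O)CC1=O | intermediate
10 | (4S)-4-hydroxy-2-(oct-2-yn-1-yl)cyclopent-2-en-1-one | CCCCCC#CCC1=C[C@@H](O)CC1=O | intermediate
11 | (4S)-4-[(tert-butyldimethylsilyl)oxy]-2-(oct-2-yn-1-yl)cyclopent-2-en-1-one | CCCCCC#CCC1=C[C@@H](O[Si](C)(C)C(C)(C)C)CC1=O | intermediate
12 | (1R,4S)-4-[(tert-butyldimethylsilyl)oxy]-2-(oct-2-yn-1-yl)cyclopent-2-en-1-ol | CCCCCC#CCC1=C[C@@H](O[Si](C)(C)C(C)(C)C)C[C@H]1O | intermediate
13 | triethyl orthoacetate | CC(OCC)(OCC)OCC | starting material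
14 | ethyl ketene acetal of 12 (1-ethoxyvinyl ether) | CCCCCC#CCC1=C[C@@H](O[Si](C)(C)C(C)(C)C)C[C@H]1OC(=C)OCC | intermediate (not isolated)
15 | ethyl 2-[(1R,5S)-5-[(tert-butyldimethylsilyl)oxy]-2-(oct-2-yn-1-yl)cyclopent-2-en-1-yl]acetate | CCCCCC#CCC1=CC[C@H](O[Si](C)(C)C(C)(C)C)[C@@H]1CC(=O)OCC | intermediate
16 | 2-[(1R,5S)-5-[(tert-butyldimethylsilyl)oxy]-2-(oct-2-yn-1-yl)cyclopent-2-en-1-yl]acetic acid | CCCCCC#CCC1=CC[C@H](O[Si](C)(C)C(C)(C)C)[C@@H]1CC(=O)O | intermediate
17 | (3aS,4S,6S,6aS)-4-[(tert-butyldimethylsilyl)oxy]-6-iodo-6a-(oct-2-yn-1-yl)hexahydro-2H-cyclopenta[b]furan-2-one | CCCCCC#CC[C@]12OC(=O)C[C@H]1[C@@H](O[Si](C)(C)C(C)(C)C)C[C@@H]2I | intermediate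
18 | (3aS,4S,6aR)-4-[(tert-butyldimethylsilyl)oxy]-6a-(oct-2-yn-1-yl)-3,3a,4,6a-tetrahydro-2H-cyclopenta[b]furan-2-one | CCCCCC#CC[C@]12OC(=O)C[C@H]1[C@@H](O[Si](C)(C)C(C)(C)C)C=C2 | intermediate
19 | (3aS,4S,6aR)-4-[(tert-butyldimethylsilyl)oxy]-6a-[(2Z)-oct-2-en-1-yl]-3,3a,4,6a-tetrahydro-2H-cyclopenta[b]furan-2-one | CCCCC/C=C\C[C@]12OC(=O)C[C@H]1[C@@H](O[Si](C)(C)C(C)(C)C)C=C2 | intermediate
20 | (3aS,4S,6aR)-4-[(tert-butyldimethylsilyl)oxy]-6a-[(2Z)-oct-2-en-1-yl]-3,3a,4,6a-tetrahydro-2H-cyclopenta[b]furan-2-ol (anomer mixture) | CCCCC/C=C\C[C@]12OC(O)C[C@H]1[C@@H](O[Si](C)(C)C(C)(C)C)C=C2 | intermediate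
21 | methyltriphenylphosphonium bromide | C[P+](c1ccccc1)(c1ccccc1)c1ccccc1.[Br-] | starting material
22 | methyl 4-chloro-4-oxobutanoate | COC(=O)CCC(Cl)=O | starting material
23 | methylenetriphenylphosphorane | C=P(c1ccccc1)(c1ccccc1)c1ccccc1 | intermediate (not isolated)
24 | methyl 4-oxo-5-(triphenylphosphoranylidene)pentanoate | COC(=O)CCC(=O)C=P(c1ccccc1)(c1ccccc1)c1ccccc1 | intermediate
25 | methyl (5E)-7-[(1S,2R,5S)-5-[(tert-butyldimethylsilyl)oxy]-2-hydroxy-2-[(2Z)-oct-2-en-1-yl]cyclopent-3-en-1-yl]-4-oxohept-5-enoate | CCCCC/C=C\C[C@@]1(O)C=C[C@H](O[Si](C)(C)C(C)(C)C)[C@@H]1C/C=C/C(=O)CCC(=O)OC | intermediate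
26 | methyl (4S,5E)-7-[(1S,2R,5S)-5-[(tert-butyldimethylsilyl)oxy]-2-hydroxy-2-[(2Z)-oct-2-en-1-yl]cyclopent-3-en-1-yl]-4-hydroxyhept-5-enoate | CCCCC/C=C\C[C@@]1(O)C=C[C@H](O[Si](C)(C)C(C)(C)C)[C@@H]1C/C=C/[C@@H](O)CCC(=O)OC | intermediate
27 | methyl (4S,5E)-4-acetoxy-7-[(1S,2R,5S)-2-acetoxy-5-[(tert-butyldimethylsilyl)oxy]-2-[(2Z)-oct-2-en-1-yl]cyclopent-3-en-1-yl]hept-5-enoate | CCCCC/C=C\C[C@@]1(OC(C)=O)C=C[C@H](O[Si](C)(C)C(C)(C)C)[C@@H]1C/C=C/[C@@H](OC(C)=O)CCC(=O)OC | intermediate
28 | methyl (4S,5E)-4-acetoxy-7-[(1S,2R,5S)-2-acetoxy-5-hydroxy-2-[(2Z)-oct-2-en-1-yl]cyclopent-3-en-1-yl]hept-5-enoate | CCCCC/C=C\C[C@@]1(OC(C)=O)C=C[C@H](O)[C@@H]1C/C=C/[C@@H](OC(C)=O)CCC(=O)OC | intermediate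
29 | methyl (4S,5E)-4-acetoxy-7-[(1R,2R)-2-acetoxy-2-[(2Z)-oct-2-en-1-yl]-5-oxocyclopent-3-en-1-yl]hept-5-enoate | CCCCC/C=C\C[C@@]1(OC(C)=O)C=CC(=O)[C@@H]1C/C=C/[C@H](CCC(=O)OC)OC(C)=O | target

**Step count and risks**

Total steps: 18. Longest linear sequence: 17 (steps 1–12 and 14–18; step 13 is a one-step side branch).

Step 14. What may go wrong: once the lactol opens, the tertiary C12 hydroxyl can add in a 5-exo conjugate fashion to the new enone and re-close a tetrahydrofuran, and the hindered lactol may open only slowly towards the stabilised ylide. The fallback sets out from 19 and esterifies the C12 oxygen before the enone exists. LiBH4 in THF should open 19 to the diol 2-[(1S,2R,5S)-5-[(tert-butyldimethylsilyl)oxy]-2-hydroxy-2-[(2Z)-oct-2-en-1-yl]cyclopent-3-en-1-yl]ethan-1-ol F1. Ac2O, Et3N and DMAP should give the diacetate F2. K2CO3 in MeOH at 0 °C should remove only the primary acetate and give the hydroxy acetate F3. Dess–Martin oxidation then gives the aldehyde F4, and Wittig reaction with 24 gives the enone acetate F5, which has no free hydroxyl. CBS reduction as in step 15 should give the 4S alcohol F6, and acetylation with Ac2O and pyridine returns to the route at 27.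

Step 15. What may go wrong: poor facial selectivity at a ketone remote from the ring stereocentres, and lactonisation of the γ-hydroxy ester during work-up. The fallback sets out from 25 and replaces catalyst control by separation and inversion. NaBH4 with CeCl3·7H2O in MeOH at −78 °C should give 26 together with its 4R epimer F7, separable by chromatography as allylic-alcohol epimers of this kind usually are. F7 is inverted by a Mitsunobu reaction (AcOH, PPh3, DIAD, THF, 0 °C), in which the tertiary C12 hydroxyl cannot take part, to give the 4S monoacetate F8. Acetylation of F8 under the conditions of step 16 returns to the route at 27.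

Step 7. What may go wrong: slow rearrangement at the carbon flanked by the cis silyloxy group, and at 140 °C with acid either loss of the silyl ether or elimination to a cyclopentadiene. The fallback sets out from 12 and uses the low-temperature Ireland–Claisen variant. Ac2O, pyridine and DMAP give the allylic acetate F9. LDA and TMSCl in THF at −78 °C give the silyl ketene acetal F10, which should rearrange suprafacially on warming to room temperature to the trimethylsilyl ester F11. Aqueous work-up hydrolyses F11 and returns to the route at acid 16, bypassing 15.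

**Further compounds**

F1 | step 14 | 2-[(1S,2R,5S)-5-[(tert-butyldimethylsilyl)oxy]-2-hydroxy-2-[(2Z)-oct-2-en-1-yl]cyclopent-3-en-1-yl]ethan-1-ol | CCCCC/C=C\C[C@@]1(O)C=C[C@H](O[Si](C)(C)C(C)(C)C)[C@@H]1CCO
F2 | step 14 | diacetate of F1 (primary and tertiary acetate) | CCCCC/C=C\C[C@@]1(OC(C)=O)C=C[C@H](O[Si](C)(C)C(C)(C)C)[C@@H]1CCOC(C)=O
F3 | step 14 | tertiary C12 acetate with free primary alcohol | CCCCC/C=C\C[C@@]1(OC(C)=O)C=C[C@H](O[Si](C)(C)C(C)(C)C)[C@@H]1CCO
F4 | step 14 | 2-[(1S,2R,5S)-2-acetoxy-5-[(tert-butyldimethylsilyl)oxy]-2-[(2Z)-oct-2-en-1-yl]cyclopent-3-en-1-yl]acetaldehyde | CCCCC/C=C\C[C@@]1(OC(C)=O)C=C[C@H](O[Si](C)(C)C(C)(C)C)[C@@H]1CC=O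
F5 | step 14 | methyl (5E)-7-[(1S,2R,5S)-2-acetoxy-5-[(tert-butyldimethylsilyl)oxy]-2-[(2Z)-oct-2-en-1-yl]cyclopent-3-en-1-yl]-4-oxohept-5-enoate | CCCCC/C=C\C[C@@]1(OC(C)=O)C=C[C@H](O[Si](C)(C)C(C)(C)C)[C@@H]1C/C=C/C(=O)CCC(=O)OC
F6 | step 14 | methyl (4S,5E)-7-[(1S,2R,5S)-2-acetoxy-5-[(tert-butyldimethylsilyl)oxy]-2-[(2Z)-oct-2-en-1-yl]cyclopent-3-en-1-yl]-4-hydroxyhept-5-enoate | CCCCC/C=C\C[C@@]1(OC(C)=O)C=C[C@H](O[Si](C)(C)C(C)(C)C)[C@@H]1C/C=C/[C@@H](O)CCC(=O)OC
F7 | step 15 | 4R epimer of 26 | CCCCC/C=C\C[C@@]1(O)C=C[C@H](O[Si](C)(C)C(C)(C)C)[C@@H]1C/C=C/[C@H](O)CCC(=O)OC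
F8 | step 15 | methyl (4S,5E)-4-acetoxy-7-[(1S,2R,5S)-5-[(tert-butyldimethylsilyl)oxy]-2-hydroxy-2-[(2Z)-oct-2-en-1-yl]cyclopent-3-en-1-yl]hept-5-enoate | CCCCC/C=C\C[C@@]1(O)C=C[C@H](O[Si](C)(C)C(C)(C)C)[C@@H]1C/C=C/[C@@H](OC(C)=O)CCC(=O)OC
F9 | step 7 | (1R,4S)-4-[(tert-butyldimethylsilyl)oxy]-2-(oct-2-yn-1-yl)cyclopent-2-en-1-yl acetate | CCCCCC#CCC1=C[C@@H](O[Si](C)(C)C(C)(C)C)C[C@H]1OC(C)=O
F10 | step 7 | trimethylsilyl ketene acetal of F9 | CCCCCC#CCC1=C[C@@H](O[Si](C)(C)C(C)(C)C)C[C@H]1OC(=C)O[Si](C)(C)C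
F11 | step 7 | trimethylsilyl ester of 16 | CCCCCC#CCC1=CC[C@H](O[Si](C)(C)C(C)(C)C)[C@@H]1CC(=O)O[Si](C)(C)C
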